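Count what a unit of reagent buys in Friday's flask before asking about second substrate.

| setting | Friday's | Sunday's | flask |
|---|---|---|---|
| starting material | 0.50 M | 0.50 M | 0.50 M |
| second substrate | 1 equiv | 1 equiv | 1.00 equiv |
| reagent | 0.70 equiv | 0.35 equiv | 0.700 equiv |
| free catalyst | 0.4 mol% | 0.4 mol% | 0.4 mol% |
| remark | the very flask that is asked about, followed so far | run made earlier |  |

| run | time / min | target / % |
|---|---|---|
| Friday's | 8.00 | 9 |
| Friday's | 15.0 | 15 |
| Friday's | 20.0 | 19 |
| Friday's | 30.0 | 26 |
| Friday's | 40.0 | 31 |
| Sunday's | 10.0 | 7 |
| Sunday's | 20.0 | 15 |
| Sunday's | 40.0 | 19 |
| Sunday's | 60.0 | 25 |
| Sunday's | 120 | 28 |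

(readings scatter by 1.5 percentage points)

- no earlier run changes the charge of second substrate; that part of a forecast is a guess

1. apparent order in second substrate when 20 % of the starting material are converted (percent change of the rate of making target for one percent more second substrate charged)

Sunday's run reads 28 % target at 120 min from 0.35 equiv of reagent. This gives the leak L, the share of charged reagent that has not appeared as target at the last reading of that run: 0.200, a reading whose target carries a scatter of 1.5 percentage points.

Two extreme versions of Friday's flask can be solved in the head. In the first, second substrate is a partner in making target, the rate is proportional to it, and the order is 1. In the second, it merely feeds the leak. With the catalyst's turns held fixed in number, one percent more second substrate then takes about L percent from the target rate, so the order is −0.200. The real flask lies between these ends, and the runs do not change the charge, so placing it is a guess. But a leak of this size, in a run whose target still rose between its last two readings, suggests a second consumer of reagent, and second substrate is a charged candidate. The reckoning here therefore commits to the lower end, near −L.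

The forecast differs in sign: it gives 0.7, higher than −L, with the remark “this is largely a guess”.

The flask gives −0.16.

    starting material + free catalyst ⇌ catalyst intermediate A (K = 27.0 /M, k = 17.0 /M/min)
    reagent + catalyst intermediate A → free catalyst + target (k = 18.0 /M/min)
    second substrate + free catalyst ⇌ catalyst intermediate B (K = 1.10 /M, k = 8.30 /M/min)
    reagent + catalyst intermediate B → free catalyst + second product (k = 22.0 /M/min)
    reagent + free catalyst ⇌ idle complex, settled at all times (K = 1.50 /M)

Carried to Friday's flask, L allows 56.0 % target from its reagent, the limiting reagent, and at 30.0 h the flask holds 56.8 % target with 0 % reagent left. At 0.574 h in this flask, catalyst intermediate B falls back 2.0 times as fast as it goes on, whereas catalyst intermediate A has a ratio of 0.20, so the ratio for B is larger, ten times the one for A. At 1.50 h Friday's flask holds 67.6 % of its catalyst as catalyst intermediate A against 9.36 % as catalyst intermediate B.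

The numbers in the tables are calculated from invented constants; the scatter is artificial.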